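The route rests on closing ring C of the upper flavan unit (O1, C2, C3, C4, C4a, C8a) last, through its aryl ether bond O1–C8a. Cationic or cycloaddition closures of this ring would be expected to favour the 2,4-cis isomer, so both stereocentres are fixed first in an open chain: C4 by rhodium-catalysed asymmetric conjugate arylation of an epiafzelechin-derived chalcone, C2 by CBS reduction. The key step, an intramolecular SNAr of the C2 alkoxide at a fluorine-bearing C8a, then forms the ring without touching either centre and so delivers the 2,4-trans arrangement. Its precursor is a (1S,3S)-3,3-diaryl-1-arylpropan-1-ol built on benzyl-protected (−)-epiafzelechin.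

Key step: step 6

Assumption: (−)-epiafzelechin (2R,3R) is taken as a purchasable chiral-pool flavan-3-ol, and its two stereocentres are carried through unchanged.
Note on descriptors: the diarylmethine carbon has the same geometry throughout; it is S in 8, 9 and 10 (the fluoroaryl group outranks the chromanyl group) and R in 11 and 12.

Step 1
Reactants: 1 (−)-epiafzelechin
Product: 2 (2R,3R)-3,5,7-tris(benzyloxy)-2-[4-(benzyloxy)phenyl]chromane
Conditions: BnBr (5 equiv), NaH (4.5 equiv), DMF, −10 °C → rt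
Reagents that add atoms: benzyl bromide, BrCc1ccccc1
Why: Williamson etherification of the three phenols and the secondary alcohol installs a single protecting-group type that should survive base, borane and rhodium catalysis and leave in one hydrogenolysis; no stereocentre is formed and C2/C3 are not touched at low temperature.

Step 2
Reactants: 2 (2R,3R)-3,5,7-tris(benzyloxy)-2-[4-(benzyloxy)phenyl]chromane
Product: 4 (2R,3R)-3,5,7-tris(benzyloxy)-2-[4-(benzyloxy)phenyl]chromane-8-carbaldehyde, via iminium chloride 3 (not isolated)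
Conditions: POCl3, DMF, 0 → 70 °C; then H2O
Reagents that add atoms: N,N-dimethylformamide, CN(C)C=O; water, O
Why: Vilsmeier–Haack formylation, in which the chloroiminium electrophile should attack C8, the most nucleophilic arene carbon of a 5,7-dialkoxychromane (flanked by O1 and the 7-benzyloxy group, the site also taken by halogenation), and iminium chloride 3 is hydrolysed on work-up; no stereocentre is formed.

Step 3
Reactants: 4 (2R,3R)-3,5,7-tris(benzyloxy)-2-[4-(benzyloxy)phenyl]chromane-8-carbaldehyde; 5 1-[4-(benzyloxy)phenyl]ethanone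
Product: 6 (E)-1-[4-(benzyloxy)phenyl]-3-[(2R,3R)-3,5,7-tris(benzyloxy)-2-[4-(benzyloxy)phenyl]chroman-8-yl]prop-2-en-1-one
Conditions: KOH, EtOH/THF, 40 °C
Reagents that add atoms: none
Why: Claisen–Schmidt aldol condensation of a non-enolisable 2,6-dialkoxybenzaldehyde with an aryl methyl ketone should give the (E)-chalcone after E1cB dehydration; no stereocentre is formed.

Step 4
Reactants: 6 (E)-1-[4-(benzyloxy)phenyl]-3-[(2R,3R)-3,5,7-tris(benzyloxy)-2-[4-(benzyloxy)phenyl]chroman-8-yl]prop-2-en-1-one; 7 [4-(benzyloxy)-2-fluorophenyl]boronic acid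
Product: 8 (3S)-1-[4-(benzyloxy)phenyl]-3-[4-(benzyloxy)-2-fluorophenyl]-3-[(2R,3R)-3,5,7-tris(benzyloxy)-2-[4-(benzyloxy)phenyl]chroman-8-yl]propan-1-one
Conditions: [Rh(OH)((S)-binap)]2 (3 mol %), 7 (3 equiv), dioxane/H2O 10:1, 50 °C
Reagents that add atoms: none
Why: Rhodium-catalysed asymmetric 1,4-addition of an arylboronic acid to an enone (Hayashi–Miyaura reaction), in which the aryl–rhodium species inserts the C2=C3 bond and the new C3 stereocentre is set by catalyst control; the (S)-BINAP complex, the one that gives (S)-3-arylcyclohexanones, is predicted by its quadrant model to deliver the aryl group to the si face of C3 and give the 3S ketone irrespective of the remote epiafzelechin centres, and the antipodal ligand would give the C3 epimer.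

Step 5
Reactants: 8 (3S)-1-[4-(benzyloxy)phenyl]-3-[4-(benzyloxy)-2-fluorophenyl]-3-[(2R,3R)-3,5,7-tris(benzyloxy)-2-[4-(benzyloxy)phenyl]chroman-8-yl]propan-1-one
Product: 9 (1S,3S)-1-[4-(benzyloxy)phenyl]-3-[4-(benzyloxy)-2-fluorophenyl]-3-[(2R,3R)-3,5,7-tris(benzyloxy)-2-[4-(benzyloxy)phenyl]chroman-8-yl]propan-1-ol
Conditions: (R)-2-methyl-CBS-oxazaborolidine (0.3 equiv), BH3·SMe2 (1.2 equiv), THF, −20 °C; then MeOH
Reagents that add atoms: none
Why: Corey–Bakshi–Shibata reduction, in which the (R)-oxazaborolidine–borane complex binds the aryl ketone with the aryl group as the large substituent and should deliver hydride to give the (1S)-carbinol (the mirror image of the (S)-catalyst/(R)-1-arylethanol pairing) under reagent control that does not depend on the C3 centre.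

Step 6
Reactants: 9 (1S,3S)-1-[4-(benzyloxy)phenyl]-3-[4-(benzyloxy)-2-fluorophenyl]-3-[(2R,3R)-3,5,7-tris(benzyloxy)-2-[4-(benzyloxy)phenyl]chroman-8-yl]propan-1-ol
Product: 11 (2S,4R)-7-(benzyloxy)-2-[4-(benzyloxy)phenyl]-4-[(2R,3R)-3,5,7-tris(benzyloxy)-2-[4-(benzyloxy)phenyl]chroman-8-yl]chromane, via potassium alkoxide 10 (not isolated)
Conditions: KHMDS (1.1 equiv), THF, 0 °C; then DMPU, 70 °C
Reagents that add atoms: none
Why: KHMDS converts the carbinol into potassium alkoxide 10, which adds to the fluorine-bearing carbon (the future C8a) to give a Meisenheimer anion that expels fluoride (addition–elimination SNAr). The closest known reaction type is the base-mediated cyclisation of 3-(2-fluoroaryl)propan-1-ols to chromans. Ring C is closed by a 6-exo-trig ipso attack, O1–C8a being the only bond formed. No stereocentre is created: C2 (from the CBS step) keeps its C–O bond and C4 (from the rhodium step) is not involved, so the (2S,4R), 2,4-trans arrangement should be carried over unchanged, which a closure through a cation at C2 or C4 would not guarantee. The step needs O-arylation to outpace base-induced epimerisation of the C4 methine; one equivalent of a base weaker than the diarylmethyl anion, the single C–F site and the meta-placed 7-benzyloxy group, which does not deactivate the ipso carbon, should secure this.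

Step 7
Reactants: 11 (2S,4R)-7-(benzyloxy)-2-[4-(benzyloxy)phenyl]-4-[(2R,3R)-3,5,7-tris(benzyloxy)-2-[4-(benzyloxy)phenyl]chroman-8-yl]chromane
Product: 12 (2R,3R)-8-[(2S,4R)-7-hydroxy-2-(4-hydroxyphenyl)chroman-4-yl]-2-(4-hydroxyphenyl)chromane-3,5,7-triol
Conditions: H2 (1 atm), Pd(OH)2/C, THF/MeOH, rt
Reagents that add atoms: none
Why: Heterogeneous hydrogenolysis of the six benzyl ethers under neutral conditions, the standard deprotection of benzyl-protected proanthocyanidins; the benzylic C2–O1 ring bonds and the C4–C8 diarylmethine bond are expected to survive short exposure and no stereocentre is touched.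

Compound list
1 | (−)-epiafzelechin, (2R,3R)-2-(4-hydroxyphenyl)chromane-3,5,7-triol | Oc1cc(O)c2c(c1)O[C@H](c1ccc(O)cc1)[C@H](O)C2 | starting material
2 | (2R,3R)-3,5,7-tris(benzyloxy)-2-[4-(benzyloxy)phenyl]chromane | C(Oc1cc(OCc2ccccc2)c2c(c1)O[C@H](c1ccc(OCc3ccccc3)cc1)[C@H](OCc1ccccc1)C2)c1ccccc1 | intermediate
3 | N-{[(2R,3R)-3,5,7-tris(benzyloxy)-2-[4-(benzyloxy)phenyl]chroman-8-yl]methylidene}-N-methylmethanaminium chloride | C[N+](C)=Cc1c(OCc2ccccc2)cc(OCc2ccccc2)c2c1O[C@H](c1ccc(OCc3ccccc3)cc1)[C@H](OCc1ccccc1)C2.[Cl-] | intermediate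
4 | (2R,3R)-3,5,7-tris(benzyloxy)-2-[4-(benzyloxy)phenyl]chromane-8-carbaldehyde | O=Cc1c(OCc2ccccc2)cc(OCc2ccccc2)c2c1O[C@H](c1ccc(OCc3ccccc3)cc1)[C@H](OCc1ccccc1)C2 | intermediate
5 | 1-[4-(benzyloxy)phenyl]ethanone | CC(=O)c1ccc(OCc2ccccc2)cc1 | starting material
6 | (E)-1-[4-(benzyloxy)phenyl]-3-[(2R,3R)-3,5,7-tris(benzyloxy)-2-[4-(benzyloxy)phenyl]chroman-8-yl]prop-2-en-1-one | O=C(/C=C/c1c(OCc2ccccc2)cc(OCc2ccccc2)c2c1O[C@H](c1ccc(OCc3ccccc3)cc1)[C@H](OCc1ccccc1)C2)c1ccc(OCc2ccccc2)cc1 | intermediate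
7 | [4-(benzyloxy)-2-fluorophenyl]boronic acid | OB(O)c1ccc(OCc2ccccc2)cc1F | starting material
8 | (3S)-1-[4-(benzyloxy)phenyl]-3-[4-(benzyloxy)-2-fluorophenyl]-3-[(2R,3R)-3,5,7-tris(benzyloxy)-2-[4-(benzyloxy)phenyl]chroman-8-yl]propan-1-one | O=C(C[C@@H](c1c(OCc2ccccc2)cc(OCc2ccccc2)c2c1O[C@H](c1ccc(OCc3ccccc3)cc1)[C@H](OCc1ccccc1)C2)c1ccc(OCc2ccccc2)cc1F)c1ccc(OCc2ccccc2)cc1 | intermediate
9 | (1S,3S)-1-[4-(benzyloxy)phenyl]-3-[4-(benzyloxy)-2-fluorophenyl]-3-[(2R,3R)-3,5,7-tris(benzyloxy)-2-[4-(benzyloxy)phenyl]chroman-8-yl]propan-1-ol | C(Oc1ccc(cc1)[C@@H](O)C[C@@H](c1c(OCc2ccccc2)cc(OCc2ccccc2)c2c1O[C@H](c1ccc(OCc3ccccc3)cc1)[C@H](OCc1ccccc1)C2)c1ccc(OCc2ccccc2)cc1F)c1ccccc1 | intermediate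
10 | potassium (1S,3S)-1-[4-(benzyloxy)phenyl]-3-[4-(benzyloxy)-2-fluorophenyl]-3-[(2R,3R)-3,5,7-tris(benzyloxy)-2-[4-(benzyloxy)phenyl]chroman-8-yl]propan-1-olate | C(Oc1ccc(cc1)[C@@H]([O-])C[C@@H](c1c(OCc2ccccc2)cc(OCc2ccccc2)c2c1O[C@H](c1ccc(OCc3ccccc3)cc1)[C@H](OCc1ccccc1)C2)c1ccc(OCc2ccccc2)cc1F)c1ccccc1.[K+] | intermediate
11 | (2S,4R)-7-(benzyloxy)-2-[4-(benzyloxy)phenyl]-4-[(2R,3R)-3,5,7-tris(benzyloxy)-2-[4-(benzyloxy)phenyl]chroman-8-yl]chromane | C(Oc1ccc(cc1)[C@@H]1C[C@@H](c2c(OCc3ccccc3)cc(OCc3ccccc3)c3c2O[C@H](c2ccc(OCc4ccccc4)cc2)[C@H](OCc2ccccc2)C3)c2ccc(OCc3ccccc3)cc2O1)c1ccccc1 | intermediate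
12 | (2R,3R)-8-[(2S,4R)-7-hydroxy-2-(4-hydroxyphenyl)chroman-4-yl]-2-(4-hydroxyphenyl)chromane-3,5,7-triol (2,4-trans upper unit) | Oc1ccc([C@@H]2C[C@@H](c3c(O)cc(O)c4c3O[C@H](c3ccc(O)cc3)[C@H](O)C4)c3ccc(O)cc3O2)cc1 | target

Total step count: 7
Longest linear sequence: 7 steps (1 → 2 → 4 → 6 → 8 → 9 → 11 → 12)

Steps most likely to fail

Step 4. Insertion at the β-carbon, which carries a doubly ortho-substituted, electron-rich aryl group, may be slow, so that protodeboronation of the 2-fluoroarylboronic acid consumes the reagent; facial discrimination may also be poor. Fallback, setting out from 2 and returning at 8: Claisen–Schmidt condensation of 5 with purchased 4-(benzyloxy)-2-fluorobenzaldehyde (O=Cc1ccc(OCc2ccccc2)cc1F; KOH, EtOH) would give (E)-3-[4-(benzyloxy)-2-fluorophenyl]-1-[4-(benzyloxy)phenyl]prop-2-en-1-one F1. An acid-catalysed Friedel–Crafts conjugate addition of 2 through its nucleophilic C8 (Sc(OTf)3 cat., CH2Cl2, rt) would then give 8 together with its C3 epimer, (3R)-1-[4-(benzyloxy)phenyl]-3-[4-(benzyloxy)-2-fluorophenyl]-3-[(2R,3R)-3,5,7-tris(benzyloxy)-2-[4-(benzyloxy)phenyl]chroman-8-yl]propan-1-one F2. Because the epiafzelechin part is enantiopure, the two are diastereomers and 8 would be separated by chromatography; this gives up catalyst control at C3 in exchange for a bond formation that follows the innate reactivity of C8.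

Step 6. Addition–elimination at an unactivated fluoroarene may be sluggish, so that prolonged heating with base leads to decomposition or to epimerisation at the diarylmethine carbon. Fallback, setting out from 6 and returning at 11, replaces SNAr by copper-catalysed Ullmann etherification of an aryl bromide. Purchased 4-(benzyloxy)-2-bromo-1-iodobenzene (Ic1ccc(OCc2ccccc2)cc1Br) would be converted by iodine–magnesium exchange (i-PrMgCl·LiCl, THF, −40 °C) and B(OiPr)3 into [4-(benzyloxy)-2-bromophenyl]boronic acid F3. The conditions of step 4 applied to 6 and F3 would give (3S)-1-[4-(benzyloxy)phenyl]-3-[4-(benzyloxy)-2-bromophenyl]-3-[(2R,3R)-3,5,7-tris(benzyloxy)-2-[4-(benzyloxy)phenyl]chroman-8-yl]propan-1-one F4. The conditions of step 5 would give (1S,3S)-1-[4-(benzyloxy)phenyl]-3-[4-(benzyloxy)-2-bromophenyl]-3-[(2R,3R)-3,5,7-tris(benzyloxy)-2-[4-(benzyloxy)phenyl]chroman-8-yl]propan-1-ol F5. Cyclisation with CuI (10 mol %), 3,4,7,8-tetramethyl-1,10-phenanthroline and Cs2CO3 in toluene at 110 °C would form the same O1–C8a bond with the carbinol centre untouched and give 11.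

Step 2. Formylation may occur partly at C6 (incomplete regioselectivity between the two doubly activated arene positions). Fallback, setting out from 2 and returning at 4: bromination with NBS (CH2Cl2, −78 → 0 °C), whose C8 selectivity on 5,7-di-O-benzyl flavan-3-ols is established, would give (2R,3R)-3,5,7-tris(benzyloxy)-2-[4-(benzyloxy)phenyl]-8-bromochromane F6; bromine–lithium exchange (n-BuLi, THF, −78 °C) and quenching with DMF would give 4.

Further compounds
F1 | step 4 | (E)-3-[4-(benzyloxy)-2-fluorophenyl]-1-[4-(benzyloxy)phenyl]prop-2-en-1-one | O=C(/C=C/c1ccc(OCc2ccccc2)cc1F)c1ccc(OCc2ccccc2)cc1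
F2 | step 4 | (3R)-1-[4-(benzyloxy)phenyl]-3-[4-(benzyloxy)-2-fluorophenyl]-3-[(2R,3R)-3,5,7-tris(benzyloxy)-2-[4-(benzyloxy)phenyl]chroman-8-yl]propan-1-one | O=C(C[C@H](c1c(OCc2ccccc2)cc(OCc2ccccc2)c2c1O[C@H](c1ccc(OCc3ccccc3)cc1)[C@H](OCc1ccccc1)C2)c1ccc(OCc2ccccc2)cc1F)c1ccc(OCc2ccccc2)cc1
F3 | step 6 | [4-(benzyloxy)-2-bromophenyl]boronic acid | OB(O)c1ccc(OCc2ccccc2)cc1Br
F4 | step 6 | (3S)-1-[4-(benzyloxy)phenyl]-3-[4-(benzyloxy)-2-bromophenyl]-3-[(2R,3R)-3,5,7-tris(benzyloxy)-2-[4-(benzyloxy)phenyl]chroman-8-yl]propan-1-one | O=C(C[C@@H](c1c(OCc2ccccc2)cc(OCc2ccccc2)c2c1O[C@H](c1ccc(OCc3ccccc3)cc1)[C@H](OCc1ccccc1)C2)c1ccc(OCc2ccccc2)cc1Br)c1ccc(OCc2ccccc2)cc1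
F5 | step 6 | (1S,3S)-1-[4-(benzyloxy)phenyl]-3-[4-(benzyloxy)-2-bromophenyl]-3-[(2R,3R)-3,5,7-tris(benzyloxy)-2-[4-(benzyloxy)phenyl]chroman-8-yl]propan-1-ol | C(Oc1ccc(cc1)[C@@H](O)C[C@@H](c1c(OCc2ccccc2)cc(OCc2ccccc2)c2c1O[C@H](c1ccc(OCc3ccccc3)cc1)[C@H](OCc1ccccc1)C2)c1ccc(OCc2ccccc2)cc1Br)c1ccccc1
F6 | step 2 | (2R,3R)-3,5,7-tris(benzyloxy)-2-[4-(benzyloxy)phenyl]-8-bromochromane | Brc1c(OCc2ccccc2)cc(OCc2ccccc2)c2c1O[C@H](c1ccc(OCc3ccccc3)cc1)[C@H](OCc1ccccc1)C2
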